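The data were computed for an exercise; scatter was added.

A starting-material charge 4.00 times larger moves side product at 2.00 min, in percent of the charge, from 16.1% in alder to 16.6% in birch, a shift of 0.5 percentage points, less than the scatter. Within these runs, then, the percentage follows time since mixing more closely than it follows the charge.

| flask | starting material | coupling partner | remark | time |
|---|---|---|---|---|
| larch | 10 mM | 40 mM | run made earlier |  |
| alder | 5 mM | 40 mM | run made earlier |  |
| birch | 20 mM | 40 mM | run made earlier |  |
| Thursday's | 10 mM | 40.0 mM (fed, over 1.5 min) | all else is in the flask from the start; the feed brings no volume worth counting | 2.0 min |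
| Wednesday's | 10 mM (fed, over 1.5 min) | 40.0 mM | all else is in the flask from the start; the feed brings no volume worth counting | 2.0 min |
| Friday's | 10 mM | 40.0 mM | everything together at the start | 2.0 min |

- larch (time / s: side product / %, tris adduct / %): 15.0: 0.8, 3.1; 30.0: 1.6, 5.8; 50.0: 4.1, 8.0; 60.0: 7.2, 9.7; 80.0: 7.5, 9.6; 90.0: 9.0, 10.9; 120: 15.7, 11.3
- alder (time / min: side product / %, tris adduct / %): 0.167: 0.2, 1.2; 0.333: 1.5, 4.2; 0.667: 1.3, 7.3; 1.00: 6.9, 11.7; 1.33: 11.7, 14.4; 2.00: 16.1, 15.8; 2.50: 23.2, 16.5
- birch (time / min: side product / %, tris adduct / %): 0.333: 0.8, 3.7; 0.667: 2.0, 3.6; 1.00: 5.1, 6.1; 1.33: 7.3, 5.5; 1.50: 8.8, 4.9; 2.00: 16.6, 3.7; 2.50: 22.4, 3.5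

(standard deviation of a reading: 1 percentage point)



- the flask with the highest amount of side product, in percent of the starting material charged ("all alike" if they lie within 1.5 percentage points) (Thursday's / Wednesday's / Friday's / all alike)
- final side product, as a percentage of the starting material charged, in Thursday's
- final side product, as a percentage of the starting material charged, in Wednesday's
- final side product, as a percentage of the starting material charged, in Friday's

A steady feed enters, on average, halfway through its span, so the fed charge at the end has a mean age τ = 1.25 min, the run time less half the feed time. Thursday's and Wednesday's share this age, and the reckoning here assumes that a fed flask follows the batch curve at its mean age. Larch, past its induction period, rises from 7.2% at 1 min to 15.7% at 2 min, and that line reads 9.32% at τ.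

Turned round, on this reckoning "all alike" needs larch to climb less than 1.5 points between τ and 2.0 min. Along the line it climbs 6.4 points, which is 4.27 times the margin, so this reckoning puts Friday's, a repeat of larch, on top.

The forecast names Friday's, with 16% there, and from a “rough stepwise estimate, scaled to the batch result” gives 10% for Thursday's and 9.5% for Wednesday's, higher than the 9.32% reckoned here.

Friday's gives 17.2%, Thursday's 9.49% and Wednesday's 9.05%.

    starting material + coupling partner → mono adduct (k = 0.920 M⁻¹ s⁻¹)
    coupling partner + mono adduct → double product (k = 3.60 M⁻¹ s⁻¹)
    coupling partner + double product ⇌ tris adduct (K = 8.30 M⁻¹, k = 0.370 M⁻¹ s⁻¹)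
    double product → side product (k = 0.00290 s⁻¹)

Friday's own curve, taken straight from 6.30% at 1.00 min to 17.2% at 2.00 min, reads 9.03% at τ, beside 9.49% in Thursday's and 9.05% in Wednesday's. While the feeds ran, up to 1.50 min, the coupling steps built double product to 49.5% in Thursday's and 43.6% in Wednesday's, with side product at 4.64% and 4.58%. After the feed, double product kept turning into side product, which in Wednesday's reached 9.05% at 2.00 min.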